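## The problem

β-Collatolic acid (20) is an unsymmetrical diaryl ether in which C8 of a 6-methoxy-3-pentylisocoumarin (ring A with its fused pyranone) is joined through oxygen to C3' of a 4',6'-dihydroxybenzoic acid (ring B) that carries a 2-oxoheptyl chain at C2'. The molecule has no stereocentre, so the task is one of regiochemistry and chemoselectivity. The ether oxygen is crowded: on ring A it sits next to the lactone-bearing C8a, and on ring B it lies between the side chain at C2' and the oxygen at C4', on a ring that is substituted at every carbon except C5'. Ring B is a 2-(2-oxoalkyl)benzoic acid at the same oxidation level as the opened form of ring A, so any reagent that closes the O2–C3 enol lactone of ring A will also lactonise ring B unless the two carboxyl groups are told apart beforehand. The finished molecule is fragile in several places: the enol lactone opens with hydroxide or alkoxide and can take up hydrogen across C3=C4, the β-resorcylic acid decarboxylates in hot acid, the aryl–CH2–ketone hydrogens are acidic, and one methyl ether has to outlast the unmasking of two phenols. The opening for a short route is that both rings show the same motif, a CH2C(=O)C5H11 group ortho to a carboxyl carbon (C4 on C4a beside C8a in ring A, the side-chain CH2 on C2' beside C1' in ring B). The target therefore contains two aryl–CH2 bonds of one kind, which a single reagent can form in a single operation.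

## Retrosynthesis

**Unmasking and lactone (20 ⇐ 19 ⇐ 17).** The last bonds cut are the three O–benzyl bonds of tribenzyl isocoumarin 19, so that the free keto acid of ring B appears only under neutral hydrogenolysis and never meets acid. Before that, the O2–C3 bond of the pyranone is cut, which leads through keto acid 18 to the bis(2-oxoheptyl) diester 17. The alternative of closing both rings and reopening ring B was rejected because hydroxide would open both lactones. Instead the two carboxyl groups are differentiated in 17 as a tert-butyl ester (ring A, acid-labile) and a benzyl ester (ring B, acid-stable). The forward step must cleave one ester and dehydrate one lactol without touching the benzyl groups.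

**The two aryl–CH2 bonds (17 ⇐ 16 + two 3).** With both rings as open keto esters, the C4a–C4 and C2'–CH2 bonds are the same kind of bond, and cutting both gives dibromide 16 and two molecules of 1-chloroheptan-2-one (3). Cutting CH2–C(=O) instead would need two benzylic anions beside two esters. Cutting on the pentyl side would leave the aryl–CH2 problem unsolved. An enolate arylation with a methyl ketone would have to choose the methyl side under base that the esters may not tolerate. The reductive coupling of two electrophiles removes 14 skeletal carbons from the precursor and defines the ketone position through the C–Cl bond. It asks the forward reaction to couple twice, once at a doubly ortho-substituted carbon, faster than the aryl groups are reduced.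

**The diaryl ether (16 ⇐ 15 ⇐ 14 ⇐ 13 + 6).** The ether is cut at the C8–O bond on the ring A side. There the carbon bears an ortho carbonyl group and can take a phenoxide by addition–elimination, whereas the C3'–O carbon of electron-rich ring B would need a copper coupling that cannot be selective beside two aryl bromides. An aldehyde activates far better than an ester, so ring A enters as fluoro aldehyde 6 and bromophenol 13 enters with its benzyl ester in place. The single aldehyde of ether 14 is then oxidised to acid 15 and alkylated to the tert-butyl ester 16. This splits the problem into two benzene rings of similar size.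

**Ring B (13 ⇐ 12 ⇐ 10 ⇐ 9 ⇐ 7 + three 8).** The C2'–Br bond is cut last: the free phenol of 12 directs bromine to its only open ortho position. The phenol C–O bond is traced to a C–B bond (boronate 11) and on to the C–Br bond of bromide 10. That bromide comes from the most activated position of tribenzyl compound 9, which is 2,4-dihydroxybenzoic acid (7) alkylated three times with benzyl bromide (8), once on the carboxylate and once on each phenol. An entry from the aldehyde oxidation level through a Dakin oxidation and a second formylation was considered. It costs two more steps and an aldehyde oxidation beside a free, electron-rich phenol, whereas 7 already has the carboxyl carbon and both oxygens in place.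

**Ring A aldehyde (6 ⇐ 4).** The formyl C–C bond is cut to aryllithium 5, which forms from 1-bromo-3-fluoro-5-methoxybenzene (4) by deprotonation at the CH between fluorine and bromine. Electrophilic formylation of this deactivated arene would be slow and unselective, while the acidity pattern places the lithium exactly where the carboxyl carbon C1 has to go.

**The chloro ketone (3 ⇐ 2 ⇐ 1).** Ketone 3 is traced to chlorohydrin 2, and the C3–C4 bond of 2 is cut to epichlorohydrin (1), with a butyl nucleophile adding at the unsubstituted epoxide carbon. Chlorination of the parent methyl ketone would not be regioselective. Opening the epoxide fixes chlorine on C1 and oxygen on C2 from the start.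

## Roads not taken

**Alternative 1:** Ring B is folded from a chain. The C1'–C2' bond is cut, which opens ring B to the diketo-dioxinone A2. In A2 the finished ring A sits as an aryloxy group on the carbon between two ketones, and the oxoheptyl ketone is masked as a dioxolane. In the forward step Et3N enolises A2, the α-carbon of the dioxinone adds to the ketone next to the ketal-bearing CH2, water is lost and ring B forms as the acetonide-masked salicylate A1.

- Merits: every substituent of ring B is placed by the chain, so no aromatic substitution has to find the right position. The C4' phenol appears free and the carboxyl group is already masked.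
- Weak points: A2 is a 2-aryloxy-1,3,5-tricarbonyl compound with several enolisable sites. O-cyclisation of an enol onto a neighbouring ketone and retro-Claisen cleavage compete with the wanted aldol. Building A2 requires attaching the hydrogen-bonded, hindered peri-hydroxyl of the ring A lactone to a diketone carbon, and the isocoumarin then has to survive a long linear sequence.
- Endgame: opening the benzodioxinone of A1 needs hydroxide or alkoxide, which also opens the isocoumarin. Removing the ketal needs acid, which is what lactonises the ring B keto acid.
- Comparison: in regiochemical certainty for ring B this road is better than the chosen plan, whose step 7 relies on directing effects. The chosen plan offers in return convergence from commercial aromatics, half the linear length, and an endgame in which ring B is unmasked under neutral conditions.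

**Alternative 2:** The O2–C3 bond of the lactone and the C=O bond of the ring B ketone are traced to two triple bonds in dialkyne A4 (ring A acid with a hept-1-ynyl group, ring B allyl ester with a hept-2-ynyl group). In the forward step Ph3PAuNTf2 in wet dioxane lets the ring A acid add 6-endo to its alkyne to give the pyranone. The carbonyl oxygen of the ring B allyl ester adds to C2 of the hept-2-ynyl chain and water releases the ketone, giving the triallyl compound A3.

- Merits: alkynes are inert carriers of both functions, one catalyst does both jobs, and the allyl groups of A3 come off with zerovalent palladium under neutral, non-reducing conditions. In this last respect the road is better than the chosen plan, whose final hydrogenolysis has to be stopped before the C3=C4 bond is reduced.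
- Weak points: the two chains differ (an sp–sp2 coupling on ring A, an sp3–sp2 propargylation on ring B with propargyl–allenyl isomerism), so the hidden symmetry is not used. The ring A acid can also close 5-exo to a five-membered alkylidene lactone. The cationic intermediate on ring B can lose its allyl group and end as a second isocoumarin ring, so the two rings are kept apart only by the acid–ester difference under one Lewis acid.
- Comparison: the chosen plan delivers the ketone oxidation level directly, uses one coupling partner for both rings, and differentiates the carboxyl groups by ester type before any ring is closed.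

**Alternative 3:** The C5–C6 bond of the ring A benzene is cut. The precursor A6 is a 4-methyl-6-pentyl-2-pyranone whose C3 carries an (E)-β-aryloxy acrylate, the aryl group being fully substituted ring B with its side chain as a ketal. In the forward step LiN(SiMe3)2 removes a proton from the 4-methyl group and the vinylogous enolate attacks the acrylate ester carbonyl. Loss of methoxide and tautomerisation give the C6 phenol A5, which is then methylated.

- Merits: the lactone and the pentyl group are present from the first step, so no selective lactonisation and no acid step are needed. The C6 oxygen appears as the only free phenol, so its methylation is unambiguous. In these two respects the road is better than the chosen plan.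
- Weak points: ring B must be made first with all its substituents, including the hindered phenol and a separately coupled, ketal-protected side chain, so the ring B problem is not reduced. A6 arises by conjugate addition of that phenol to an alkynyl ester, and only the alkene isomer with pyranone and ester cis can cyclise. The strong base can also deprotonate the α-CH2 of the pentyl group, open the pyranone, or send the carbanion into the ring B benzyl ester.
- Comparison: the chosen plan is shorter, keeps strong base away from the lactone altogether, and installs both side chains at once.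

Key step: step 11

## Route

Remark: the target has no stereocentre. Epichlorohydrin is used as the racemate, and the one stereocentre on the route (C2 of 2) is removed by oxidation in step 2.

Step 1
Reactants: 1 epichlorohydrin (racemic 2-(chloromethyl)oxirane)
Product: 2 1-chloroheptan-2-ol (racemic)
Conditions: n-BuMgBr, CuI (10 mol%), THF, −40 → 0 °C; then 1 M HCl
Reagents that add atoms: butylmagnesium bromide, CCCC[Mg]Br
Why: Copper-catalysed Grignard opening of the epoxide at its unsubstituted carbon; at low temperature and with an acidic quench the chloride is neither displaced nor lost by reclosure to an epoxide. The carbinol centre is racemic and disappears in step 2.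

Step 2
Reactants: 2 1-chloroheptan-2-ol
Product: 3 1-chloroheptan-2-one
Conditions: Dess–Martin periodinane, CH2Cl2, 0 °C → rt
Reagents that add atoms: none
Why: Dess–Martin oxidation of a secondary alcohol under non-basic conditions, so the α-chloro ketone is not exposed to epoxide formation or Favorskii chemistry.

Step 3
Reactants: 4 1-bromo-3-fluoro-5-methoxybenzene
Product: 6 2-bromo-6-fluoro-4-methoxybenzaldehyde, via aryllithium 5 (not isolated)
Conditions: LiN(i-Pr)2, THF, −78 °C; DMF, −78 → 0 °C; then 1 M HCl
Reagents that add atoms: N,N-dimethylformamide, CN(C)C=O
Why: Directed ortho-lithiation at the CH flanked by fluorine and bromine, the most acidic position of 4, followed by formylation with DMF. At −78 °C the ortho-bromo aryllithium 5 should neither lose LiBr to an aryne nor undergo halogen migration.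

Step 4
Reactants: 7 2,4-dihydroxybenzoic acid; 8 benzyl bromide (three molecules are incorporated)
Product: 9 benzyl 2,4-bis(benzyloxy)benzoate
Conditions: BnBr (3.5 equiv), K2CO3 (4 equiv), DMF, 60 °C
Reagents that add atoms: benzyl bromide, BrCc1ccccc1 (second molecule of 8, for the 4-O-benzyl ether); benzyl bromide, BrCc1ccccc1 (third molecule of 8, for the 2-O-benzyl ether)
Why: Threefold Williamson-type alkylation in one operation: the carboxylate takes the first molecule of 8 as the benzyl ester, the 4-phenoxide the second and the hydrogen-bonded 2-phenoxide the third. Warming and a small excess of 8 are needed for the last, slowest alkylation.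

Step 5
Reactants: 9 benzyl 2,4-bis(benzyloxy)benzoate
Product: 10 benzyl 2,4-bis(benzyloxy)-5-bromobenzoate
Conditions: NBS, MeCN, 0 °C → rt
Reagents that add atoms: N-bromosuccinimide, O=C1CCC(=O)N1Br
Why: Electrophilic aromatic bromination at C5, which is para to the 2-benzyloxy group, ortho to the 4-benzyloxy group and meta to the ester. C3 between the two ethers is shielded and C6 is not activated.

Step 6
Reactants: 10 benzyl 2,4-bis(benzyloxy)-5-bromobenzoate
Product: 12 benzyl 2,4-bis(benzyloxy)-5-hydroxybenzoate, via pinacol boronate 11 (not isolated)
Conditions: B2pin2, PdCl2(dppf) (3 mol%), KOAc, 1,4-dioxane, 90 °C; then THF, 30% H2O2, aq. NaHCO3, 0 °C → rt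
Reagents that add atoms: bis(pinacolato)diboron, CC1(C)OB(OC1(C)C)B1OC(C)(C)C(C)(C)O1 (its boron stays only in 11); hydrogen peroxide, OO (phenol oxygen of 12)
Why: Miyaura borylation followed by oxidative C–B to C–O migration, which places the oxygen on the carbon that carried bromine. Only acetate and hydrogencarbonate are present as bases, so the benzyl ester should survive.

Step 7
Reactants: 12 benzyl 2,4-bis(benzyloxy)-5-hydroxybenzoate
Product: 13 benzyl 4,6-bis(benzyloxy)-2-bromo-3-hydroxybenzoate
Conditions: NBS, i-Pr2NH (10 mol%), CH2Cl2, 0 °C
Reagents that add atoms: N-bromosuccinimide, O=C1CCC(=O)N1Br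
Why: Amine-mediated ortho-bromination of a phenol: the hydrogen-bonded N-bromoamine delivers bromine to the one free position ortho to the hydroxyl, between OH and the ester, the pattern known for 3-hydroxy-4-alkoxybenzoates and -benzaldehydes. The competing CH between the two benzyloxy groups is flanked on both sides.

Step 8
Reactants: 13 benzyl 4,6-bis(benzyloxy)-2-bromo-3-hydroxybenzoate; 6 2-bromo-6-fluoro-4-methoxybenzaldehyde
Product: 14 benzyl 4,6-bis(benzyloxy)-2-bromo-3-(3-bromo-2-formyl-5-methoxyphenoxy)benzoate
Conditions: Cs2CO3, DMF, 80 °C
Reagents that add atoms: none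
Why: Nucleophilic aromatic substitution: the phenoxide adds at the fluorine-bearing carbon ortho to the formyl group and fluoride leaves from the Meisenheimer adduct. Bromide ortho to the same formyl group is a much poorer leaving group in this mechanism, and the phenoxide, meta to its ester, stays nucleophilic despite its two ortho substituents.

Step 9
Reactants: 14 benzyl 4,6-bis(benzyloxy)-2-bromo-3-(3-bromo-2-formyl-5-methoxyphenoxy)benzoate
Product: 15 2-{4,6-bis(benzyloxy)-3-[(benzyloxy)carbonyl]-2-bromophenoxy}-6-bromo-4-methoxybenzoic acid
Conditions: NaClO2, NaH2PO4, 2-methyl-2-butene, t-BuOH/THF/H2O, 0 °C → rt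
Reagents that add atoms: sodium chlorite, [Na+].[O-]Cl=O
Why: Pinnick oxidation, which tolerates hindered aryl aldehydes, aryl bromides, benzyl ethers and esters. The alkene traps hypochlorous acid so the electron-rich ring B is not chlorinated.

Step 10
Reactants: 15 2-{4,6-bis(benzyloxy)-3-[(benzyloxy)carbonyl]-2-bromophenoxy}-6-bromo-4-methoxybenzoic acid
Product: 16 tert-butyl 2-{4,6-bis(benzyloxy)-3-[(benzyloxy)carbonyl]-2-bromophenoxy}-6-bromo-4-methoxybenzoate
Conditions: Cl3CC(=NH)O-t-Bu, CH2Cl2/cyclohexane, rt → 40 °C
Reagents that add atoms: tert-butyl 2,2,2-trichloroacetimidate, CC(C)(C)OC(=N)C(Cl)(Cl)Cl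
Why: Esterification by O-alkylation: the acid protonates the imidate and its carboxylate captures the tert-butyl cation. Crowding at the 2,6-disubstituted carbonyl carbon does not matter because that carbon is never attacked.

Step 11
Reactants: 16 tert-butyl 2-{4,6-bis(benzyloxy)-3-[(benzyloxy)carbonyl]-2-bromophenoxy}-6-bromo-4-methoxybenzoate; 3 1-chloroheptan-2-one (two molecules are incorporated)
Product: 17 tert-butyl 2-{4,6-bis(benzyloxy)-3-[(benzyloxy)carbonyl]-2-(2-oxoheptyl)phenoxy}-4-methoxy-6-(2-oxoheptyl)benzoate
Conditions: NiBr2(bpy) (20 mol%), NBu4BF4, DMF, Zn anode, Ni-foam cathode, undivided cell, constant current, 40 °C, slow addition of 3 (5 equiv)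
Reagents that add atoms: none
Why: Cathodic reduction of NiBr2(bpy) gives zerovalent nickel, which inserts into each C–Br bond of 16; both bromides are ortho to an ester, which speeds oxidative addition. The arylnickel bromide is reduced to a monovalent aryl species that takes up the C–Cl bond of 3 (or receives the zinc enolate formed from 3 and the zinc ions released at the anode), and reductive elimination from the aryl(2-oxoheptyl)nickel intermediate forms the aryl–CH2 bond and returns nickel to the cycle, with the zinc anode supplying the electrons. The closest known reaction type is the nickel-catalysed electroreductive cross-coupling of aryl halides with α-chloro ketones and α-chloro esters at a sacrificial anode, used here twice on one molecule. No ring is closed and no stereocentre is formed; the new bonds are C4a–C4 of ring A and C2'–CH2 of ring B. The ketone ends on its methyl side because the C–Cl bond, not an enolate equilibrium, defines the site. The step needs cross-coupling to outrun biaryl formation, hydrodebromination and reductive loss of 3: slow addition keeps the easily reduced chloro ketone scarce, the ortho substituents hinder aryl–aryl coupling, and the two C–Br carbons cannot reach each other within the molecule. Esters, benzyl ethers and the diaryl ether are not reduced at the potential of the nickel couple, and the tert-butyl and benzyl esters prevent either new keto ester from lactonising.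

Step 12
Reactants: 17 tert-butyl 2-{4,6-bis(benzyloxy)-3-[(benzyloxy)carbonyl]-2-(2-oxoheptyl)phenoxy}-4-methoxy-6-(2-oxoheptyl)benzoate
Product: 19 benzyl 4,6-bis(benzyloxy)-3-[(6-methoxy-1-oxo-3-pentyl-1H-isochromen-8-yl)oxy]-2-(2-oxoheptyl)benzoate, via keto acid 18 (not isolated)
Conditions: TFA/CH2Cl2 (1:4), 0 °C → rt; then (CF3CO)2O, 0 °C → rt
Reagents that add atoms: none
Why: Acidolysis of the tert-butyl ester with loss of isobutene frees only the ring A acid; its oxygen adds to the neighbouring ketone to give a six-membered lactol, and the anhydride drives dehydration to the isocoumarin. The benzyl ester of ring B is stable to trifluoroacetic acid, so ring B stays an open keto ester.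

Step 13
Reactants: 19 benzyl 4,6-bis(benzyloxy)-3-[(6-methoxy-1-oxo-3-pentyl-1H-isochromen-8-yl)oxy]-2-(2-oxoheptyl)benzoate
Product: 20 β-collatolic acid, 4,6-dihydroxy-3-[(6-methoxy-1-oxo-3-pentyl-1H-isochromen-8-yl)oxy]-2-(2-oxoheptyl)benzoic acid
Conditions: H2 (1 atm), 10% Pd/C, EtOAc, rt, stopped after three equivalents of H2
Reagents that add atoms: none
Why: Hydrogenolysis of one benzyl ester and two aryl benzyl ethers under neutral conditions, so the ring B keto acid is never exposed to acid. The trisubstituted C3=C4 bond of the enol lactone and the ketone should react far more slowly than O–benzyl bonds.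

## Compound list

1 | epichlorohydrin (racemic) | ClCC1CO1 | starting material
2 | 1-chloroheptan-2-ol (racemic) | CCCCCC(O)CCl | intermediate
3 | 1-chloroheptan-2-one | CCCCCC(=O)CCl | intermediate
4 | 1-bromo-3-fluoro-5-methoxybenzene | COc1cc(F)cc(Br)c1 | starting material
5 | (2-bromo-6-fluoro-4-methoxyphenyl)lithium | COc1cc(F)c([Li])c(Br)c1 | intermediate (not isolated)
6 | 2-bromo-6-fluoro-4-methoxybenzaldehyde | COc1cc(F)c(C=O)c(Br)c1 | intermediate
7 | 2,4-dihydroxybenzoic acid | O=C(O)c1ccc(O)cc1O | starting material
8 | benzyl bromide | BrCc1ccccc1 | starting material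
9 | benzyl 2,4-bis(benzyloxy)benzoate | O=C(OCc1ccccc1)c1ccc(OCc2ccccc2)cc1OCc1ccccc1 | intermediate
10 | benzyl 2,4-bis(benzyloxy)-5-bromobenzoate | O=C(OCc1ccccc1)c1cc(Br)c(OCc2ccccc2)cc1OCc1ccccc1 | intermediate
11 | benzyl 2,4-bis(benzyloxy)-5-(4,4,5,5-tetramethyl-1,3,2-dioxaborolan-2-yl)benzoate | O=C(OCc1ccccc1)c1cc(B2OC(C)(C)C(C)(C)O2)c(OCc2ccccc2)cc1OCc1ccccc1 | intermediate (not isolated)
12 | benzyl 2,4-bis(benzyloxy)-5-hydroxybenzoate | O=C(OCc1ccccc1)c1cc(O)c(OCc2ccccc2)cc1OCc1ccccc1 | intermediate
13 | benzyl 4,6-bis(benzyloxy)-2-bromo-3-hydroxybenzoate | O=C(OCc1ccccc1)c1c(Br)c(O)c(OCc2ccccc2)cc1OCc1ccccc1 | intermediate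
14 | benzyl 4,6-bis(benzyloxy)-2-bromo-3-(3-bromo-2-formyl-5-methoxyphenoxy)benzoate | COc1cc(Br)c(C=O)c(Oc2c(Br)c(C(=O)OCc3ccccc3)c(OCc4ccccc4)cc2OCc5ccccc5)c1 | intermediate
15 | 2-{4,6-bis(benzyloxy)-3-[(benzyloxy)carbonyl]-2-bromophenoxy}-6-bromo-4-methoxybenzoic acid | COc1cc(Br)c(C(=O)O)c(Oc2c(Br)c(C(=O)OCc3ccccc3)c(OCc4ccccc4)cc2OCc5ccccc5)c1 | intermediate
16 | tert-butyl 2-{4,6-bis(benzyloxy)-3-[(benzyloxy)carbonyl]-2-bromophenoxy}-6-bromo-4-methoxybenzoate | COc1cc(Br)c(C(=O)OC(C)(C)C)c(Oc2c(Br)c(C(=O)OCc3ccccc3)c(OCc4ccccc4)cc2OCc5ccccc5)c1 | intermediate
17 | tert-butyl 2-{4,6-bis(benzyloxy)-3-[(benzyloxy)carbonyl]-2-(2-oxoheptyl)phenoxy}-4-methoxy-6-(2-oxoheptyl)benzoate | COc1cc(CC(=O)CCCCC)c(C(=O)OC(C)(C)C)c(Oc2c(CC(=O)CCCCC)c(C(=O)OCc3ccccc3)c(OCc4ccccc4)cc2OCc5ccccc5)c1 | intermediate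
18 | 2-{4,6-bis(benzyloxy)-3-[(benzyloxy)carbonyl]-2-(2-oxoheptyl)phenoxy}-4-methoxy-6-(2-oxoheptyl)benzoic acid | COc1cc(CC(=O)CCCCC)c(C(=O)O)c(Oc2c(CC(=O)CCCCC)c(C(=O)OCc3ccccc3)c(OCc4ccccc4)cc2OCc5ccccc5)c1 | intermediate (not isolated)
19 | benzyl 4,6-bis(benzyloxy)-3-[(6-methoxy-1-oxo-3-pentyl-1H-isochromen-8-yl)oxy]-2-(2-oxoheptyl)benzoate | CCCCCc1cc2cc(OC)cc(Oc3c(CC(=O)CCCCC)c(C(=O)OCc4ccccc4)c(OCc5ccccc5)cc3OCc6ccccc6)c2c(=O)o1 | intermediate
20 | β-collatolic acid | CCCCCC(=O)Cc1c(Oc2cc(OC)cc3cc(CCCCC)oc(=O)c23)c(O)cc(O)c1C(=O)O | target

## Step count and risks

Total: 13 steps. Longest linear sequence: 10 steps (steps 4 to 13, from 7 to 20). The side branches are steps 1–2 (to 3) and step 3 (to 6).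

**Step 11 (key step).** The most likely failure is hydrodebromination at the doubly ortho-substituted ring B carbon, where the crowded arylnickel species picks up hydrogen before it meets the ketone partner. The reaction may also stall after one coupling, and the acidic ArCH2C(=O) position of the product may be arylated further. Fallback: the same two bonds are formed from 16 with a nucleophilic ketone equivalent under palladium catalysis. Purchased heptan-2-one F1 is converted with LiN(i-Pr)2 and Me3SiCl in THF at −78 °C into the kinetic, terminal silyl enol ether 2-(trimethylsilyloxy)hept-1-ene F2. Dibromide 16 and an excess of F2 are then coupled with Pd(OAc)2, P(t-Bu)3, Bu3SnF and CsF in toluene at 85 °C, a known α-arylation of silyl enol ethers through tin enolates that tolerates esters. The sequence returns to the route at 17.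

**Step 7.** Bromine may enter at the CH between the two benzyloxy groups, which is activated by both ethers, or enter twice. Fallback: the position is fixed by directed metalation instead of electrophilic substitution. Phenol 12 is protected with MeOCH2Cl and i-Pr2NEt as benzyl 2,4-bis(benzyloxy)-5-(methoxymethoxy)benzoate F3. (2,2,6,6-Tetramethylpiperidin-1-yl)MgCl·LiCl in THF at 0 °C magnesiates the CH flanked by the ester and the acetal oxygen to give the arylmagnesium chloride F4 (not isolated). Quenching with BrCl2C–CCl2Br gives benzyl 4,6-bis(benzyloxy)-2-bromo-3-(methoxymethoxy)benzoate F5, and HCl in dioxane/water removes the acetal. The sequence returns at 13.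

**Step 12.** Under trifluoroacetic acid, benzyl ethers of the electron-rich ring B may be lost, with the benzyl cation alkylating that ring. Dehydration of the lactol may stop short, or the ring B ketone and benzyl ester may take part in a second lactonisation. Fallback: deprotection and ring closure are separated and Brønsted acid is avoided. ZnBr2 in CH2Cl2 at rt cleaves the tert-butyl ester of 17 and keto acid 18 is isolated. Ac2O and NaOAc at 60 °C then convert 18 into the mixed acetic anhydride F6, whose ketone enol oxygen is acylated intramolecularly. The sequence returns at 19.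

**Step 13.** Hydrogen may add across C3=C4 of the isocoumarin before all three benzyl groups are gone, and the liberated β-resorcylic acid may decarboxylate if the mixture is warmed. Fallback: the benzyl groups are removed from 19 without hydrogen, by BCl3 and pentamethylbenzene in CH2Cl2 at −78 °C. This Lewis-acid debenzylation with a cation scavenger leaves the non-chelated methyl ether and the alkene alone and gives 20 directly, with no new intermediate.

## Further compounds

F1 | step 11 | heptan-2-one | CCCCCC(C)=O
F2 | step 11 | 2-(trimethylsilyloxy)hept-1-ene | CCCCCC(=C)O[Si](C)(C)C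
F3 | step 7 | benzyl 2,4-bis(benzyloxy)-5-(methoxymethoxy)benzoate | COCOc1cc(C(=O)OCc2ccccc2)c(OCc2ccccc2)cc1OCc1ccccc1
F4 | step 7 | {3,5-bis(benzyloxy)-2-[(benzyloxy)carbonyl]-6-(methoxymethoxy)phenyl}magnesium chloride | COCOc1c([Mg]Cl)c(C(=O)OCc2ccccc2)c(OCc2ccccc2)cc1OCc1ccccc1
F5 | step 7 | benzyl 4,6-bis(benzyloxy)-2-bromo-3-(methoxymethoxy)benzoate | COCOc1c(Br)c(C(=O)OCc2ccccc2)c(OCc2ccccc2)cc1OCc1ccccc1
F6 | step 12 | acetic 2-{4,6-bis(benzyloxy)-3-[(benzyloxy)carbonyl]-2-(2-oxoheptyl)phenoxy}-4-methoxy-6-(2-oxoheptyl)benzoic anhydride | COc1cc(CC(=O)CCCCC)c(C(=O)OC(C)=O)c(Oc2c(CC(=O)CCCCC)c(C(=O)OCc3ccccc3)c(OCc4ccccc4)cc2OCc5ccccc5)c1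
F0 | step 13 | none | none
A1 | alternative 1 | 7-hydroxy-6-[(6-methoxy-1-oxo-3-pentyl-1H-isochromen-8-yl)oxy]-2,2-dimethyl-5-[(2-pentyl-1,3-dioxolan-2-yl)methyl]-4H-1,3-benzodioxin-4-one | CCCCCc1cc2cc(OC)cc(Oc3c(O)cc4OC(C)(C)OC(=O)c4c3CC5(CCCCC)OCCO5)c2c(=O)o1
A2 | alternative 1 | 8-{[1-(2,2-dimethyl-4-oxo-4H-1,3-dioxin-6-yl)-2,4-dioxo-5-(2-pentyl-1,3-dioxolan-2-yl)pentan-3-yl]oxy}-6-methoxy-3-pentyl-1H-isochromen-1-one | CCCCCc1cc2cc(OC)cc(OC(C(=O)CC3=CC(=O)OC(C)(C)O3)C(=O)CC4(CCCCC)OCCO4)c2c(=O)o1
A3 | alternative 2 | allyl 4,6-bis(allyloxy)-3-[(6-methoxy-1-oxo-3-pentyl-1H-isochromen-8-yl)oxy]-2-(2-oxoheptyl)benzoate | CCCCCc1cc2cc(OC)cc(Oc3c(OCC=C)cc(OCC=C)c(C(=O)OCC=C)c3CC(=O)CCCCC)c2c(=O)o1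
A4 | alternative 2 | 2-{4,6-bis(allyloxy)-3-[(allyloxy)carbonyl]-2-(hept-2-yn-1-yl)phenoxy}-6-(hept-1-yn-1-yl)-4-methoxybenzoic acid | CCCCCC#Cc1cc(OC)cc(Oc2c(OCC=C)cc(OCC=C)c(C(=O)OCC=C)c2CC#CCCCC)c1C(=O)O
A5 | alternative 3 | benzyl 4,6-bis(benzyloxy)-3-[(6-hydroxy-1-oxo-3-pentyl-1H-isochromen-8-yl)oxy]-2-[(2-pentyl-1,3-dioxolan-2-yl)methyl]benzoate | CCCCCc1cc2cc(O)cc(Oc3c(OCc4ccccc4)cc(OCc5ccccc5)c(C(=O)OCc6ccccc6)c3CC7(CCCCC)OCCO7)c2c(=O)o1
A6 | alternative 3 | benzyl 4,6-bis(benzyloxy)-3-{[(E)-3-methoxy-1-(4-methyl-2-oxo-6-pentyl-2H-pyran-3-yl)-3-oxoprop-1-en-1-yl]oxy}-2-[(2-pentyl-1,3-dioxolan-2-yl)methyl]benzoate | CCCCCc1cc(C)c(/C(Oc2c(OCc3ccccc3)cc(OCc4ccccc4)c(C(=O)OCc5ccccc5)c2CC6(CCCCC)OCCO6)=C\C(=O)OC)c(=O)o1
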